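**Retrosynthetic overview**
1. Last step: one hydrogenation saturates a side-chain C2′=C3′ alkene and removes two O-benzyl groups. Benzyl ethers are used because BBr3-type phenol demethylation would also cleave the side-chain methyl ether.
2. C2′=C3′: cross-metathesis of a (3R)-3-allyl-6,8-bis(benzyloxy)dihydroisocoumarin with (S)-9-methoxydec-1-ene. The latter comes from (S)-propylene oxide (source of C10′) and a C7 Grignard reagent, then O-methylation.
3. Key bond C3–C1′: Brown asymmetric allylboration of an ortho-(2-oxoethyl)resorcylate ester with an allyl-B(Ipc)2 reagent joins the ring fragment to the allyl fragment and sets C3 as R.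
4. The aldehyde comes from methyl orsellinate by O-benzylation, lateral lithiation/carbomethoxylation (Claisen-type) to the homophthalate, and half-reduction of the aliphatic ester.
5. Rings: the benzene ring is bought. The δ-lactone (ring B) is the only ring made and closes by transesterification directly after the key step.

Assumption: the target is read as (3R,10′S), with side-chain carbons numbered C1′–C11′ from the ring. Compound 8 is bought as its salt-free pentane solution. Compound 18 forms as an E/Z mixture (E drawn) and both isomers converge in step 8.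

**Route**

Step 1
Reactants: 1 methyl orsellinate (methyl 2,4-dihydroxy-6-methylbenzoate)
Product: 3 methyl 2,4-bis(benzyloxy)-6-methylbenzoate, via 4-O-benzyl monoether 2 (not isolated)
Conditions: BnBr (2.5 equiv), K2CO3 (3 equiv), DMF, 60 °C, 12 h
Reagents that add atoms: benzyl bromide, BrCc1ccccc1
Why: Williamson etherification in which the free 4-OH reacts first and the chelated 2-OH follows at 60 °C with excess reagent, giving phenol protection that is later removed by hydrogenolysis without touching the side-chain methyl ether.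

Step 2
Reactants: 3 methyl 2,4-bis(benzyloxy)-6-methylbenzoate
Product: 5 methyl 2,4-bis(benzyloxy)-6-(2-methoxy-2-oxoethyl)benzoate, via benzylic lithium species 4 (not isolated)
Conditions: LiN(i-Pr)2 (2.2 equiv), THF, −78 °C, 30 min; (MeO)2CO (1.5 equiv), −78 → −20 °C; then AcOH
Reagents that add atoms: dimethyl carbonate, COC(=O)OC
Why: Lateral lithiation of the ortho-toluate gives a dienolate that is C-acylated by the carbonate in a Claisen-type condensation, and the second equivalent of base takes up the more acidic homophthalate product so that it is not acylated twice.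

Step 3
Reactants: 5 methyl 2,4-bis(benzyloxy)-6-(2-methoxy-2-oxoethyl)benzoate
Product: 7 methyl 2,4-bis(benzyloxy)-6-(2-oxoethyl)benzoate, via aluminium hemiacetal 6 (not isolated)
Conditions: i-Bu2AlH (1.1 equiv), CH2Cl2, −78 °C, 1 h; then aq. KNaC4H4O6, → rt; used crude at once
Reagents that add atoms: none
Why: Chemoselective partial ester reduction, because the unhindered aliphatic ester is attacked at −78 °C while the di-ortho-substituted, electron-rich aryl ester is not, and the tetrahedral aluminium hemiacetal survives until hydrolysis releases the aldehyde.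

Step 4
Reactants: 7 methyl 2,4-bis(benzyloxy)-6-(2-oxoethyl)benzoate; 8 (+)-B-allyldiisopinocampheylborane [(+)-Ipc2B(allyl), the reagent derived from (−)-α-pinene]
Product: 11 (3R)-3-allyl-6,8-bis(benzyloxy)-3,4-dihydro-1H-isochromen-1-one, via borinate ester 9 (not isolated), via hydroxy ester 10 (not isolated)
Conditions: 8 (1.3 equiv, 1 M in pentane), Et2O, −100 → −78 °C, 2 h; then 3 M aq. NaOH, 30% H2O2, 0 °C → rt; then p-TsOH·H2O (10 mol%), toluene, 50 °C; recrystallise
Reagents that add atoms: none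
Why: Brown asymmetric allylboration, the key fragment coupling that forms C3–C1′ through a closed chair transition state in which the (−)-α-pinene-derived reagent delivers allyl to the Re face of the aldehyde to give the (R)-carbinol, after which oxidative work-up frees the alcohol and acid-catalysed transesterification closes ring B.

Step 5
Reactants: 12 7-bromohept-1-ene; 13 (S)-propylene oxide
Product: 15 (2S)-dec-9-en-2-ol, via Grignard reagent 14 (not isolated)
Conditions: Mg, THF, 40 °C; then CuI (10 mol%), 13 (0.85 equiv), −30 → 0 °C; then 1 M aq. HCl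
Reagents that add atoms: none
Why: Copper-catalysed SN2 opening of the terminal epoxide by the Grignard reagent occurs only at the unsubstituted carbon, so the purchased (S) stereocentre is carried over unchanged as C10′.

Step 6
Reactants: 15 (2S)-dec-9-en-2-ol
Product: 17 (9S)-9-methoxydec-1-ene, via sodium alkoxide 16 (not isolated)
Conditions: NaH (1.5 equiv), THF, 0 °C; MeI (2 equiv), 0 °C → rt
Reagents that add atoms: iodomethane, CI
Why: Williamson O-methylation of the alkoxide, in which no bond to the stereocentre is broken.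

Step 7
Reactants: 11 (3R)-3-allyl-6,8-bis(benzyloxy)-3,4-dihydro-1H-isochromen-1-one; 17 (9S)-9-methoxydec-1-ene
Product: 18 (3R)-6,8-bis(benzyloxy)-3-[(2E,10S)-10-methoxyundec-2-en-1-yl]-3,4-dihydro-1H-isochromen-1-one
Conditions: 17 (3 equiv), second-generation Grubbs catalyst RuCl2(=CHPh)(PCy3)(1,3-dimesitylimidazolidin-2-ylidene) (5 mol%), CH2Cl2, 40 °C, 12 h
Reagents that add atoms: none
Why: Olefin cross-metathesis of two unhindered terminal alkenes is driven by ethene loss and an excess of the cheap partner, and the E/Z ratio does not matter because the alkene is hydrogenated next.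

Step 8
Reactants: 18 (3R)-6,8-bis(benzyloxy)-3-[(2E,10S)-10-methoxyundec-2-en-1-yl]-3,4-dihydro-1H-isochromen-1-one
Product: 20 (3R)-6,8-dihydroxy-3-[(10S)-10-methoxyundecyl]-3,4-dihydro-1H-isochromen-1-one, via saturated dibenzyl ether 19 (not isolated)
Conditions: H2 (1 atm), 10% Pd/C, EtOAc–EtOH, rt, 6 h
Reagents that add atoms: none
Why: Catalytic hydrogenation of the alkene followed by O-benzyl hydrogenolysis on the same catalyst, with no allylic or benzylic C–O bond at either stereocentre and an inert alkyl methyl ether and lactone.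

**Compound list**
1 | methyl orsellinate (methyl 2,4-dihydroxy-6-methylbenzoate) | COC(=O)c1c(C)cc(O)cc1O | starting material
2 | methyl 4-(benzyloxy)-2-hydroxy-6-methylbenzoate | COC(=O)c1c(C)cc(OCc2ccccc2)cc1O | intermediate
3 | methyl 2,4-bis(benzyloxy)-6-methylbenzoate | COC(=O)c1c(C)cc(OCc2ccccc2)cc1OCc1ccccc1 | intermediate
4 | [3,5-bis(benzyloxy)-2-(methoxycarbonyl)benzyl]lithium (lateral lithio-dienolate of 3) | [Li]Cc1cc(OCc2ccccc2)cc(OCc2ccccc2)c1C(=O)OC | intermediate
5 | methyl 2,4-bis(benzyloxy)-6-(2-methoxy-2-oxoethyl)benzoate | COC(=O)Cc1cc(OCc2ccccc2)cc(OCc2ccccc2)c1C(=O)OC | intermediate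
6 | methyl 2,4-bis(benzyloxy)-6-{2-[(diisobutylalumanyl)oxy]-2-methoxyethyl}benzoate (hemiacetal carbon racemic) | COC(Cc1cc(OCc2ccccc2)cc(OCc2ccccc2)c1C(=O)OC)O[Al](CC(C)C)CC(C)C | intermediate
7 | methyl 2,4-bis(benzyloxy)-6-(2-oxoethyl)benzoate | O=CCc1cc(OCc2ccccc2)cc(OCc2ccccc2)c1C(=O)OC | intermediate
8 | (+)-B-allyldiisopinocampheylborane, from (−)-α-pinene | C=CCB([C@H]1C[C@H]2C[C@@H]([C@@H]1C)C2(C)C)[C@H]1C[C@H]2C[C@@H]([C@@H]1C)C2(C)C | starting material
9 | (2R)-1-[3,5-bis(benzyloxy)-2-(methoxycarbonyl)phenyl]pent-4-en-2-yl diisopinocampheylborinate | C=CC[C@H](Cc1cc(OCc2ccccc2)cc(OCc2ccccc2)c1C(=O)OC)OB([C@H]1C[C@H]2C[C@@H]([C@@H]1C)C2(C)C)[C@H]1C[C@H]2C[C@@H]([C@@H]1C)C2(C)C | intermediate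
10 | methyl 2,4-bis(benzyloxy)-6-[(2R)-2-hydroxypent-4-en-1-yl]benzoate | C=CC[C@@H](O)Cc1cc(OCc2ccccc2)cc(OCc2ccccc2)c1C(=O)OC | intermediate
11 | (3R)-3-allyl-6,8-bis(benzyloxy)-3,4-dihydro-1H-isochromen-1-one | C=CC[C@@H]1Cc2cc(OCc3ccccc3)cc(OCc3ccccc3)c2C(=O)O1 | intermediate
12 | 7-bromohept-1-ene | C=CCCCCCBr | starting material
13 | (S)-propylene oxide [(2S)-2-methyloxirane] | C[C@H]1CO1 | starting material
14 | hept-6-en-1-ylmagnesium bromide | C=CCCCCC[Mg]Br | intermediate
15 | (2S)-dec-9-en-2-ol | C[C@H](O)CCCCCCC=C | intermediate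
16 | sodium (2S)-dec-9-en-2-olate | C[C@H]([O-])CCCCCCC=C.[Na+] | intermediate
17 | (9S)-9-methoxydec-1-ene | CO[C@@H](C)CCCCCCC=C | intermediate
18 | (3R)-6,8-bis(benzyloxy)-3-[(2E,10S)-10-methoxyundec-2-en-1-yl]-3,4-dihydro-1H-isochromen-1-one | CO[C@@H](C)CCCCCC/C=C/C[C@@H]1Cc2cc(OCc3ccccc3)cc(OCc3ccccc3)c2C(=O)O1 | intermediate
19 | (3R)-6,8-bis(benzyloxy)-3-[(10S)-10-methoxyundecyl]-3,4-dihydro-1H-isochromen-1-one | CO[C@@H](C)CCCCCCCCC[C@@H]1Cc2cc(OCc3ccccc3)cc(OCc3ccccc3)c2C(=O)O1 | intermediate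
20 | (3R)-6,8-dihydroxy-3-[(10S)-10-methoxyundecyl]-3,4-dihydro-1H-isochromen-1-one | CO[C@@H](C)CCCCCCCCC[C@@H]1Cc2cc(O)cc(O)c2C(=O)O1 | target

**Totals**
Total step count: 8. Longest linear sequence: 6 steps (steps 1, 2, 3, 4, 7, 8, from 1 to 20); the chain branch (steps 5 and 6) joins at step 7.

**Steps most likely to fail**

Step 3. The risks are over-reduction to the alcohol, which lactonises to a dead-end isochromanone, and enol-lactonisation of the sensitive arylacetaldehyde 7. The fallback sets out from 5 and comes back at 7. Only the unhindered aliphatic ester of 5 is saponified (LiOH, 1.05 equiv, THF–H2O, 0 °C) to give 2-[3,5-bis(benzyloxy)-2-(methoxycarbonyl)phenyl]acetic acid F1. This is coupled with MeNHOMe·HCl (EDC·HCl, HOBt, i-Pr2NEt, CH2Cl2) to the Weinreb amide methyl 2,4-bis(benzyloxy)-6-{2-[methoxy(methyl)amino]-2-oxoethyl}benzoate F2. Reduction of F2 with i-Bu2AlH (THF, −78 °C) goes through a chelated tetrahedral intermediate that cannot be reduced further, and hydrolysis delivers 7.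

Step 4. The risk is an enantiomeric excess below about 95%; the minor C3 epimer becomes a hard-to-separate diastereomer after step 7. A further risk is partial lactone hydrolysis during the alkaline oxidative work-up. The fallback sets out from 7 and comes back at 10, and it sets C3 by kinetic resolution of an epoxide instead of by allyl transfer. Aldehyde 7 is methylenated (Ph3P=CH2 from Ph3PCH3Br and KOt-Bu, THF, −78 → 0 °C) to methyl 2-allyl-4,6-bis(benzyloxy)benzoate F3. Epoxidation (mCPBA, NaHCO3, CH2Cl2) gives racemic methyl 2,4-bis(benzyloxy)-6-(oxiran-2-ylmethyl)benzoate F4. Jacobsen hydrolytic kinetic resolution with (S,S)-(salen)Co(OAc) (trivalent cobalt, 0.5 mol%) and H2O (0.55 equiv) leaves methyl 2,4-bis(benzyloxy)-6-{[(2S)-oxiran-2-yl]methyl}benzoate F5 in high ee. The hydrolysed enantiomer, methyl 2,4-bis(benzyloxy)-6-[(2R)-2,3-dihydroxypropyl]benzoate F6, is removed by chromatography. The catalyst sense is assigned by analogy with simple alkyl oxiranes and should be confirmed by Mosher analysis of 10; if it is reversed, the mirror-image catalyst is used. CuI-catalysed opening of F5 at its CH2 terminus with CH2=CHMgBr (THF, −40 °C) gives 10, since the (S)-epoxide maps onto the (R)-alcohol through a change of CIP ranks only. Compound 10 is lactonised to 11 as in step 4.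

Step 7. The risks are statistical product mixtures, homodimer of 11 and incomplete conversion. The fallback sets out from 11 and 17 and comes back at 18, replacing metathesis by a Julia–Kocienski olefination.
- The alkene of 11 is cleaved (OsO4 cat., NaIO4, 2,6-lutidine, dioxane–H2O) to 2-[(3S)-6,8-bis(benzyloxy)-1-oxo-3,4-dihydro-1H-isochromen-3-yl]acetaldehyde F7.
- F7 is reduced at once (NaBH4, MeOH, 0 °C) to (3S)-6,8-bis(benzyloxy)-3-(2-hydroxyethyl)-3,4-dihydro-1H-isochromen-1-one F8.
- Mitsunobu reaction with 1-phenyl-1H-tetrazole-5-thiol (PPh3, DIAD, THF) gives (3S)-6,8-bis(benzyloxy)-3-{2-[(1-phenyl-1H-tetrazol-5-yl)sulfanyl]ethyl}-3,4-dihydro-1H-isochromen-1-one F9.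
- mCPBA oxidation gives (3S)-6,8-bis(benzyloxy)-3-{2-[(1-phenyl-1H-tetrazol-5-yl)sulfonyl]ethyl}-3,4-dihydro-1H-isochromen-1-one F10.
- Ozonolysis of 17 (O3, CH2Cl2, −78 °C; then PPh3) gives (8S)-8-methoxynonanal F11.
- Adding KN(SiMe3)2 to F10 and F11 (DME, −60 °C → rt) gives 18 as the E alkene.

The (3S) descriptors of F7–F10 reflect changed CIP ranks only; the geometry at C3 is that of 11. The sulfonyl carbanion has no β leaving group, so the lactone is not opened.

**Further compounds**
F1 | step 3 | 2-[3,5-bis(benzyloxy)-2-(methoxycarbonyl)phenyl]acetic acid | OC(=O)Cc1cc(OCc2ccccc2)cc(OCc2ccccc2)c1C(=O)OC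
F2 | step 3 | methyl 2,4-bis(benzyloxy)-6-{2-[methoxy(methyl)amino]-2-oxoethyl}benzoate | CON(C)C(=O)Cc1cc(OCc2ccccc2)cc(OCc2ccccc2)c1C(=O)OC
F3 | step 4 | methyl 2-allyl-4,6-bis(benzyloxy)benzoate | C=CCc1cc(OCc2ccccc2)cc(OCc2ccccc2)c1C(=O)OC
F4 | step 4 | racemic methyl 2,4-bis(benzyloxy)-6-(oxiran-2-ylmethyl)benzoate | COC(=O)c1c(CC2CO2)cc(OCc3ccccc3)cc1OCc1ccccc1
F5 | step 4 | methyl 2,4-bis(benzyloxy)-6-{[(2S)-oxiran-2-yl]methyl}benzoate | COC(=O)c1c(C[C@H]2CO2)cc(OCc3ccccc3)cc1OCc1ccccc1
F6 | step 4 | methyl 2,4-bis(benzyloxy)-6-[(2R)-2,3-dihydroxypropyl]benzoate | COC(=O)c1c(C[C@@H](O)CO)cc(OCc3ccccc3)cc1OCc1ccccc1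
F7 | step 7 | 2-[(3S)-6,8-bis(benzyloxy)-1-oxo-3,4-dihydro-1H-isochromen-3-yl]acetaldehyde | O=CC[C@@H]1Cc2cc(OCc3ccccc3)cc(OCc3ccccc3)c2C(=O)O1
F8 | step 7 | (3S)-6,8-bis(benzyloxy)-3-(2-hydroxyethyl)-3,4-dihydro-1H-isochromen-1-one | OCC[C@@H]1Cc2cc(OCc3ccccc3)cc(OCc3ccccc3)c2C(=O)O1
F9 | step 7 | (3S)-6,8-bis(benzyloxy)-3-{2-[(1-phenyl-1H-tetrazol-5-yl)sulfanyl]ethyl}-3,4-dihydro-1H-isochromen-1-one | c1ccc(cc1)-n1nnnc1SCC[C@@H]1Cc2cc(OCc3ccccc3)cc(OCc3ccccc3)c2C(=O)O1
F10 | step 7 | (3S)-6,8-bis(benzyloxy)-3-{2-[(1-phenyl-1H-tetrazol-5-yl)sulfonyl]ethyl}-3,4-dihydro-1H-isochromen-1-one | c1ccc(cc1)-n1nnnc1S(=O)(=O)CC[C@@H]1Cc2cc(OCc3ccccc3)cc(OCc3ccccc3)c2C(=O)O1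
F11 | step 7 | (8S)-8-methoxynonanal | CO[C@@H](C)CCCCCCC=O
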